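C1–C9 = bicyclo[3.3.1]nonane-2,4,9-trione (C1 isobutyryl, C3 quaternary, C5 geranyl, C6 H2, C7 H, C8 Me2); C10 H2 (on C7)–C11 H (on C3) complete the homoadamantane; C11–C12 Me2–C13 H2–C14 H2–C3 is the cyclopentane. Target = (1S,3S,5R,7R,11R).
Last disconnection C1–C8: C1 is the central carbon of a β-triketone (C2=O, C9=O, isobutyryl C=O) and C8 is a fully substituted dimethyl carbon on C7, so the bond is the union of a stabilised enolate and a tertiary carbocation; the seven-membered ring C3–C4–C5–C6–C7–C10–C11 already holds C8 over C1 (precursor: tertiary alcohol 20).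
C5–C6 (seven-membered ring) by intramolecular Michael addition to a 2-methylene ester on C7; the ester carbon becomes C8 with MeMgBr; geranyl goes to C5 by palladium allylation and isobutyryl to C1 by O→C acyl shift.
C3–C14 (cyclopentane) by alkylative dearomatisation of a chroman ketal, made from phloroglucinol and an α-keto enoate by enantioselective Friedel–Crafts addition (sets C11); the ketal ring from the oxygen on C2 to C7 is a temporary tether that relays C11 to C3 and tells C5 from C1, and is hydrolysed in step 6.
Ring order: chroman ketal (temporary) → cyclopentane with dearomatised six-membered ring → seven-membered ring → cyclohexanone ring C1–C8–C7–C6–C5–C9, which closes the cage.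

Key step: step 10

Assumption: ylide 6 is taken as a catalogue reagent (otherwise one step from ethyl bromopyruvate and PPh3); 9, 10, 11 and 13 are carried as mixtures of epimers at the ketal carbon, which becomes sp2 in step 6; atom numbers in names are those of the target.

Step 1
Reactants: 1 isobutyronitrile; 2 1-bromo-2-chloroethane
Product: 3 4-chloro-2,2-dimethylbutanenitrile
Conditions: LiN(i-Pr)2, THF, −78 °C; then 2, −78 °C → rt
Reagents that add atoms: none
Why: The lithiated nitrile is C-alkylated by SN2 displacement of bromide, the better leaving group of 2, which installs C12 with its two methyls and the C13–C14 chloride handle; no stereocentre is formed.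

Step 2
Reactants: 3 4-chloro-2,2-dimethylbutanenitrile
Product: 5 4-chloro-2,2-dimethylbutanal, via N-aluminated aldimine 4 (not isolated)
Conditions: i-Bu2AlH, toluene, −78 °C; then 1 M HCl, 0 °C
Reagents that add atoms: water, O
Why: Nitrile half-reduction: a single hydride transfer gives the N-aluminated aldimine, stable at −78 °C, which acidic work-up hydrolyses to the aldehyde (C11).

Step 3
Reactants: 5 4-chloro-2,2-dimethylbutanal; 6 ethyl 3-(triphenylphosphoranylidene)pyruvate
Product: 7 ethyl (E)-7-chloro-5,5-dimethyl-2-oxohept-3-enoate
Conditions: toluene, 80 °C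
Reagents that add atoms: none
Why: Wittig olefination with the stabilised acyl ylide should give the E enoate (thermodynamic selectivity of stabilised ylides) from an aldehyde that cannot enolise.

Step 4
Reactants: 7 ethyl (E)-7-chloro-5,5-dimethyl-2-oxohept-3-enoate; 8 phloroglucinol
Product: 10 ethyl (4R)-4-(4-chloro-2-methylbutan-2-yl)-2-ethoxy-5,7-dihydroxychromane-2-carboxylate, via chroman hemiketal 9 (not isolated)
Conditions: quinine-derived bifunctional squaramide (10 mol%), 8 (3 equiv), THF, 0 °C → rt; then EtOH, camphorsulfonic acid (cat.), 3 Å sieves, rt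
Reagents that add atoms: ethanol, CCO
Why: Bifunctional amine/squaramide catalysis binds the two-point α-keto enoate and the phenol for a Friedel–Crafts conjugate addition whose face at C11 is chosen by the catalyst (the pseudo-enantiomer, quinine- or quinidine-derived, that gives 4R is used), the ortho-OH closes the hemiketal, and acid/EtOH turns it into the base-stable ketal that tethers C7 to the oxygen on C2 and blocks retro-Michael cleavage.

Step 5
Reactants: 10 ethyl (4R)-4-(4-chloro-2-methylbutan-2-yl)-2-ethoxy-5,7-dihydroxychromane-2-carboxylate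
Product: 11 spiro ketal (C3–C14 closed; ketal ring O-on-C2 to C7 retained; six-membered ring C4(OH)=C5H–C9(=O)–C1H=C2)
Conditions: KOt-Bu (2.5 equiv), t-BuOH/THF, 65 °C; then aq. NH4Cl
Reagents that add atoms: none
Why: Alkylative dearomatisation (C-alkylation of a phloroglucinol dianion at its substituted carbon, as in syncarpic acid syntheses) closes the cyclopentane 5-exo-tet at C3, which is ortho and para to the two phenoxides; the chain can only reach the face of C3 on which C12 stands, so the chroman tether fixes C3 relative to C11 (cis 5/6 fusion).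

Step 6
Reactants: 11 spiro ketal; 12 geranyl acetate
Product: 14 keto ester (spiro[4.5]decane trione with geranyl on C5; C1 H2; CH2–CO–CO2Et on C11), via geranylated ketal 13 (not isolated)
Conditions: Pd(PPh3)4 (5 mol%), Et3N, THF, 40 °C; then 1 M HCl, THF, rt
Reagents that add atoms: water, O
Why: Tsuji–Trost allylation: only C5 lies between two free carbonyl/enol oxygens (C1 is masked as the α-carbon of the enol ether to the ketal), the soft enolate attacks the unsubstituted terminus of the π-geranyl complex of divalent palladium with the E alkene retained, and dilute acid then hydrolyses the labile mixed ketal to free the α-keto ester and the C1 H2 dione.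

Step 7
Reactants: 14 keto ester; 15 isobutyryl chloride
Product: 17 C1-isobutyryl triketone (enolised 2-acyl-1,3-dione C2/C1/C9; geranyl on C5), via enol isobutyrate 16 (not isolated)
Conditions: Et3N, CH2Cl2, 0 °C; then DMAP (20 mol%), MeCN, 40 °C
Reagents that add atoms: none
Why: O-Acylation followed by DMAP-catalysed 1,3-acyl shift (Steglich-type rearrangement of enol esters, the standard entry to 2-acylcyclohexane-1,3-diones) should end at C1 because only there is the product an enolisable, hydrogen-bonded triketone, whereas acylation at the substituted C5 is reversible.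

Step 8
Reactants: 17 C1-isobutyryl triketone
Product: 19 bicyclic ester (C5–C6 closed; CO2Et on C7; seven-membered ring C3–C4–C5–C6–C7–C10–C11), via 2-methylene ester 18 (not isolated)
Conditions: Ph3PCH3Br/KN(SiMe3)2 (3.2 equiv), THF, −78 °C → rt; then AcOH, −78 °C
Reagents that add atoms: methyltriphenylphosphonium bromide, C[P+](c1ccccc1)(c1ccccc1)c1ccccc1.[Br-]
Why: Wittig methylenation of the α-keto group (the only carbonyl not masked as a potassium enolate) gives acrylate 18, to which the C5 enolate adds by 7-endo-trig Michael reaction on the face held by the C11 tether (sets C5), and kinetic protonation of the ester enolate from the convex face should place CO2Et on the concave side of C7, syn to C12 as required.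

Step 9
Reactants: 19 bicyclic ester
Product: 20 tertiary alcohol (C7–C(CH3)2OH)
Conditions: MeMgBr (5 equiv), THF, −20 → 0 °C; then aq. NH4Cl
Reagents that add atoms: methylmagnesium bromide, C[Mg]Br
Why: Double Grignard addition converts the ester into the tertiary carbinol that becomes C8, while the triketone is protected as its magnesium enolate and the C4 ketone is shielded by two quaternary neighbours.

Step 10
Reactants: 20 tertiary alcohol
Product: 22 CNP0313870.1, via tertiary mesylate 21 (not isolated)
Conditions: MsCl, Et3N, CH2Cl2, −20 °C; then (CF3)2CHOH, rt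
Reagents that add atoms: none
Why: Mesylation of the tertiary carbinol (via sulfene) gives 21, which ionises in the ionising medium to the tertiary C8 cation, and C1 of the triethylammonium acyl-triketone enolate, held over it on the concave face by the ring C3–C4–C5–C6–C7–C10–C11, captures it (intramolecular SN1 C-alkylation). The closest known reaction type is the cationic C-alkylation of dearomatised acylphloroglucinol triketones by prenyl-derived tertiary cations that gives bicyclo[3.3.1]nonane-trione (type A) cores, the laboratory copy of the biosynthetic step. One bond closes two rings: the cyclohexanone ring C1–C8–C7–C6–C5–C9 (6-exo attack of the endocyclic enolate on the cation) and the second seven-membered ring C1–C2–C3–C11–C10–C7–C8, which completes the homoadamantane. The only new stereocentre, C1, is dictated by the framework, because C8 can reach only the face of the planar enolate that carries the C6–C7–C10 bridge. The step needs C- over O-alkylation and over proton loss: C8 sits over C1 and not over the oxygens on C2 and C9, tertiary enol ethers formed at those oxygens should re-ionise in hexafluoroisopropanol and funnel to the irreversible C–C product, and a 1,2-hydride shift between C8 and C7 can return a minor C7 epimer to the productive cation. The geranyl alkenes never meet a strong Brønsted acid because the medium stays buffered by triethylamine.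

Compound list
1 | isobutyronitrile | CC(C)C#N | starting material
2 | 1-bromo-2-chloroethane | ClCCBr | starting material
3 | 4-chloro-2,2-dimethylbutanenitrile | CC(C)(CCCl)C#N | intermediate
4 | N-(diisobutylalumanyl) aldimine of 4-chloro-2,2-dimethylbutanal | CC(C)(CCCl)C=N[Al](CC(C)C)CC(C)C | intermediate
5 | 4-chloro-2,2-dimethylbutanal | CC(C)(CCCl)C=O | intermediate
6 | ethyl 3-(triphenylphosphoranylidene)pyruvate | CCOC(=O)C(=O)C=P(c1ccccc1)(c1ccccc1)c1ccccc1 | starting material
7 | ethyl (E)-7-chloro-5,5-dimethyl-2-oxohept-3-enoate | CCOC(=O)C(=O)/C=C/C(C)(C)CCCl | intermediate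
8 | phloroglucinol (benzene-1,3,5-triol) | Oc1cc(O)cc(O)c1 | starting material
9 | ethyl (4R)-4-(4-chloro-2-methylbutan-2-yl)-2,5,7-trihydroxychromane-2-carboxylate (hemiketal; C2 epimers) | CCOC(=O)C1(O)C[C@H](C(C)(C)CCCl)c2c(O)cc(O)cc2O1 | intermediate
10 | ethyl (4R)-4-(4-chloro-2-methylbutan-2-yl)-2-ethoxy-5,7-dihydroxychromane-2-carboxylate (C2 epimers) | CCOC(=O)C1(OCC)C[C@H](C(C)(C)CCCl)c2c(O)cc(O)cc2O1 | intermediate
11 | spiro ketal: cyclopentane C3–C14–C13–C12–C11 cis-fused to the ketal pyran O–C7(OEt)(CO2Et)–C10–C11–C3–C2; C3 and C11 as in 22 | CCOC(=O)C1(OCC)C[C@@H]2C(C)(C)CC[C@@]23C(O)=CC(=O)C=C3O1 | intermediate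
12 | geranyl acetate | CC(C)=CCC/C(C)=C/COC(C)=O | starting material
13 | C5-(E)-geranyl derivative of 11 | CCOC(=O)C1(OCC)C[C@@H]2C(C)(C)CC[C@@]23C(O)=C(C/C=C(\C)CCC=C(C)C)C(=O)C=C3O1 | intermediate
14 | keto ester: ethyl 2-oxopropanoate unit on C11 of the C5-geranyl spiro[4.5]decane trione; C3 and C11 as in 22 | CCOC(=O)C(=O)C[C@@H]1C(C)(C)CC[C@@]12C(O)=C(C/C=C(\C)CCC=C(C)C)C(=O)CC2=O | intermediate
15 | isobutyryl chloride | CC(C)C(Cl)=O | starting material
16 | enol isobutyrate of 14 (O-acyl on the C2 oxygen) | CCOC(=O)C(=O)C[C@@H]1C(C)(C)CC[C@@]12C(O)=C(C/C=C(\C)CCC=C(C)C)C(=O)C=C2OC(=O)C(C)C | intermediate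
17 | C1-isobutyryl triketone of 14 (enolised) | CCOC(=O)C(=O)C[C@@H]1C(C)(C)CC[C@@]12C(O)=C(C/C=C(\C)CCC=C(C)C)C(=O)C(C(=O)C(C)C)=C2O | intermediate
18 | 2-methylene ester (acrylate) from 17 | CCOC(=O)C(=C)C[C@@H]1C(C)(C)CC[C@@]12C(O)=C(C/C=C(\C)CCC=C(C)C)C(=O)C(C(=O)C(C)C)=C2O | intermediate
19 | bicyclic ester: C5–C6 bond closed; CO2Et on C7; C3, C5, C7, C11 as in 22 | CC(C)=CCC/C(C)=C/C[C@@]12C[C@H](C(=O)OCC)C[C@@H]3C(C)(C)CC[C@]3(C1=O)C(O)=C(C(=O)C(C)C)C2=O | intermediate
20 | tertiary alcohol: C7–C(CH3)2OH; C3, C5, C7, C11 as in 22 | CC(C)=CCC/C(C)=C/C[C@@]12C[C@H](C(C)(C)O)C[C@@H]3C(C)(C)CC[C@]3(C1=O)C(O)=C(C(=O)C(C)C)C2=O | intermediate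
21 | tertiary methanesulfonate of 20 | CC(C)=CCC/C(C)=C/C[C@@]12C[C@H](C(C)(C)OS(C)(=O)=O)C[C@@H]3C(C)(C)CC[C@]3(C1=O)C(O)=C(C(=O)C(C)C)C2=O | intermediate
22 | CNP0313870.1, (1S,3S,5R,7R,11R) in the numbering of the overview | CC(C)=CCC/C(C)=C/C[C@@]12C[C@H]3C[C@@H]4C(C)(C)CC[C@]4(C1=O)C(=O)[C@@](C(=O)C(C)C)(C2=O)C3(C)C | target

Total step count: 10. Longest linear sequence: 10 steps (1 → 22).

Steps most likely to fail

Step 4. The conjugate addition to the neopentyl-type γ-carbon may be slow, so that uncatalysed or 1,2-addition background erodes the facial selectivity at C11. Fallback (resolution in place of catalyst control): 7 and 8 are combined under Sc(OTf)3 catalysis, which should give the hemiketal as a racemate, that is 9 together with its enantiomer ethyl (4S)-4-(4-chloro-2-methylbutan-2-yl)-2,5,7-trihydroxychromane-2-carboxylate F1. Ketalisation as in step 4 then gives 10 together with its enantiomer ethyl (4S)-4-(4-chloro-2-methylbutan-2-yl)-2-ethoxy-5,7-dihydroxychromane-2-carboxylate F2. The two are separated by preparative chromatography on a chiral stationary phase, and the route continues from 10.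

Step 8. The basic ylide may deprotonate next to the keto ester (enolisation, retro-Michael opening of C3–C11), the keto group may be masked as hemiketal or aldolate, and protonation at C7 may be unselective. Fallback (addition–elimination olefination without a basic ylide, ring closure as a separate operation): 17 is treated with Me3SiCH2Li/CeCl3 at −78 °C to give the β-hydroxysilane F3. Acetic acid or silica gel then effects Peterson elimination to the 2-methylene ester 18, which is isolated. Cs2CO3 in MeCN at 0 °C followed by a cold acetic acid quench closes the ring to 19.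

Step 10. Sulfonylation may occur at the triketone enol oxygen instead of the tertiary alcohol, or proton loss from the C8 cation may outrun C–C bond formation. Fallback (alkene activation in place of leaving-group ionisation): 20 is dehydrated with methyl N-(triethylammoniosulfonyl)carbamate to the isopropenyl compound F4. Ph3PAuCl/AgOTf (monovalent gold) then catalyses Markovnikov hydroalkylation of the 1,1-disubstituted alkene by C1 of the triketone, which should give 22 directly.

Further compounds
F1 | step 4 | ethyl (4S)-4-(4-chloro-2-methylbutan-2-yl)-2,5,7-trihydroxychromane-2-carboxylate | CCOC(=O)C1(O)C[C@@H](C(C)(C)CCCl)c2c(O)cc(O)cc2O1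
F2 | step 4 | ethyl (4S)-4-(4-chloro-2-methylbutan-2-yl)-2-ethoxy-5,7-dihydroxychromane-2-carboxylate | CCOC(=O)C1(OCC)C[C@@H](C(C)(C)CCCl)c2c(O)cc(O)cc2O1
F3 | step 8 | β-hydroxysilane from 17 (C7 carries OH, CH2SiMe3 and CO2Et) | CCOC(=O)C(O)(C[Si](C)(C)C)C[C@@H]1C(C)(C)CC[C@@]12C(O)=C(C/C=C(\C)CCC=C(C)C)C(=O)C(C(=O)C(C)C)=C2O
F4 | step 10 | isopropenyl compound from 20 (C7–C(CH3)=CH2) | CC(C)=CCC/C(C)=C/C[C@@]12C[C@H](C(C)=C)C[C@@H]3C(C)(C)CC[C@]3(C1=O)C(O)=C(C(=O)C(C)C)C2=O
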